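Remark (assumption): steroid-type locants are used for the decalin (ring A = C1–C5 and C10, ring B = C5–C10, C3 = ether carbon, C11 = carbinol carbon), and 2-allyl-4-bromophenol is taken to be a catalogue compound (otherwise two steps from 4-bromophenol by O-allylation and Claisen rearrangement).

## Structural features

The target joins a honokiol-type biaryl to C3 of a trans-fused decalin through an aryl–oxygen bond. One benzene ring of the biaryl carries a free phenol ortho to an allyl group; the other carries an allyl group para to the ether oxygen and the biaryl bond ortho to it. The decalin has four stereocentres, (3R,5S,7R,10S): the quaternary C10 (axial methyl) and C5 (H) are adjacent and define the trans fusion, C3 is fully substituted with an equatorial methyl and an axial aryloxy group, and C7 carries an equatorial 2-hydroxypropan-2-yl group (C11) cis to the C10 methyl. Fragile groups are the tertiary alkyl aryl ether (ionisation or elimination in acid), the two allyl groups (migration into conjugation, hydrogenation, oxidation), the free phenol and the tertiary alcohol. The real difficulties are the hindered axial C3–O–aryl bond next to an ortho aryl group, and the 1,4-relationship between the quaternary C10 and C7, which no ring-fusion reaction sets by itself. The key step exploits the fact that C3 (oxygen) and C10 (methyl) are para to each other across ring A, so ring A is a masked p-cresol. A C7-stereogenic chain attached at C5 can therefore close ring B by C9–C10 bond formation at the methyl-bearing para carbon, which cannot rearomatise and so delivers the C3 carbonyl, the C10 quaternary centre and the C4=C5 handle for the trans fusion in one operation.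

## Logic of the disconnections

32 ⇒ 31. The C11 O–H bond is traced back to an O–Si bond. The silyl group is needed from step 8 to step 16 and is removed last because that final step forms no bond to carbon. The gain is a single free tertiary alcohol in 22 instead of two. The forward step must cleave a hindered tertiary silyl ether without acid (tertiary aryl ether) and without hot strong base (allyl groups).

31 ⇒ 30. The aryl–allyl C–C bond on the ether-bearing ring is cut, leaving chlorine. An allyl group would not survive the oxidation that leads to 25, whereas C–Cl passes untouched through steps 15–18. The gain is a simple dihaloarene as aryl donor. The forward step must couple an electron-rich aryl chloride without moving either double bond.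

30 ⇒ 27 + 29. The biaryl C–C bond is cut. This is the convergent point: the second ring arrives with its phenol and allyl group in place. The gain is two fragments of unequal size, the smaller made in one step. The forward coupling must take place at C–Br next to a bulky tertiary alkoxy group and leave C–Cl alone.

29 ⇒ 28. The C–B bond is cut to C–Br. The reason is that 28 already holds the allyl and hydroxyl groups in the right positions. The gain is a one-step fragment. The borylation must tolerate the free phenol and the allyl group.

27 ⇒ 22 + 25. The aryl–O bond is cut, not the C3–O bond. Cutting on the aryl side keeps C3 out of the bond-forming event, whereas cutting C3–O would mean uncontrolled substitution at a tertiary carbon. The gain is large: the decalin becomes a mono-alcohol and the arene a hypervalent iodine aryl donor. The forward step must arylate a hindered axial tertiary alkoxide and transfer the correct one of the two aryl ligands.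

25 ⇒ 23. The bond from iodine to the trimethoxyphenyl ring is cut. The reason is that this ring serves only as the non-transferred ligand. The gain is a one-pot assembly from 23. The oxidation must stop at trivalent iodine and the arylation must occur only once.

22 ⇒ 21. The C3–CH3 bond is cut, giving the C3 ketone that the dearomatisation supplies. The gain is the loss of one stereocentre. The forward addition must deliver methyl equatorially so that oxygen ends up axial.

21 ⇒ 19. The C5–H and C4–H bonds are removed, giving the C4=C5 enone. The reason is that dissolving-metal reduction of a 10-methyl octalone reliably gives the trans fusion. The gain is the loss of the C5 stereocentre. The reduction must stop at the ketone.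

19 ⇒ 18. The C1–H and C2–H bonds are removed, giving the cross-conjugated dienone. The reason is that 18 is the direct product of the dearomatisation. No stereocentre is lost, but the two steps 12 and 13 together convert a flat ring into the trans-decalone. The hydrogenation must distinguish the disubstituted C1=C2 bond from the trisubstituted C4=C5 bond.

18 ⇒ 16. The C9–C10 bond is cut and ring A becomes a phenol. The reason is the para relationship of C3 and C10. The gain is the largest in the route: a bicycle with a quaternary stereocentre becomes a flat arene with one stereocentre on a side chain. The forward step needs para C-alkylation with the methyl cis to the C7 group. Three features of 16 are chosen to make this safe: the C11 oxygen is silylated (no tetrahydrofuran), the leaving group is a bromide that can be installed with the phenol free, and one equivalent of base makes the phenolate the only base present. A variant with both ortho carbons blocked is held in reserve.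

16 ⇒ 15. The C9–Br bond is exchanged for C9–OH. The reason is that the alkylating function should appear only one step before it is used. The gain is a stable diol-type precursor. The bromination must not touch the phenol or the silyl ether.

15 ⇒ 14. The two O–benzyl bonds (phenol and C9–O) are re-formed. Both oxygens need masking during the enolate and Grignard steps, and one group for both means one deprotection. The gain is a fully protected, non-acidic chain. The hydrogenolysis must spare the silyl ether.

14 ⇒ 13. The C11 O–Si bond is cut. The reason is that the silyl group can only be put on once the carbinol exists. The gain is minor but necessary. The silylation of a tertiary alcohol needs a silyl triflate.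

13 ⇒ 11. Both C11–CH3 bonds are cut, back to the ester carbonyl. The reason is that an acyl group at C11 is what makes C7 accessible by enolate alkylation. The gain is two carbons. The double addition must not epimerise C7 through the intermediate ketone 12.

11 ⇒ 10. The ester C–O bond is exchanged for the imide C–N bond. The reason is that the auxiliary must come off before the Grignard step. The gain is recovery of 6. The cleavage must attack the exocyclic carbonyl and leave C7 intact.

10 ⇒ 8 + 4. The C6–C7 bond is cut. It is the only bond in the route made under auxiliary control, and it joins the arene to the chain. The gain is two achiral or simple fragments. The alkylation must occur on the enolate face that leads to the 7R arrangement of the decalin.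

8 ⇒ 5 + 6. The N–acyl bond is cut. The reason is that both components are catalogue compounds. The gain is complete. The acylation must take place at nitrogen through an activated form of 5.

4 ⇒ 3 ⇒ 2 ⇒ 1. The benzylic C–Br bond, the benzylic C–O bond (by reduction of the ester) and the two O–benzyl bonds are traced back in turn. The reason is that 1 has the methyl, hydroxyl and carboxyl groups in the required 1,2,4-pattern. The gain is a catalogue arene. The forward steps must leave the aryl benzyl ether untouched.

## Other disconnections considered

Alternative 1: The cut is the C7–C8 bond of ring B together with the C11–O bond. The precursor is the monocyclic hydroxy aldehyde A1, a ring A cyclohexane that already holds C3, C5 and C10 and carries a formylmethyl arm on C10 and a prenyl group on C5. In the forward direction dilute aqueous H2SO4 would protonate the aldehyde, C7 of the trisubstituted alkene would attack C8 through a chair, and water would trap the C11 cation to give the triol A2.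
- In its favour: ring B, the C7 stereocentre and the C11 hydroxyl arise together from an inexpensive acid, and C11 needs no protecting group. On this point the alternative is better than the chosen plan, which spends one step on silylation and one on desilylation.
- Against it here: A2 carries a C8 hydroxyl that the target lacks, so a deoxygenation sequence must follow in the presence of two tertiary alcohols. The later O-arylation would have to tell the C3 hydroxyl from the C11 hydroxyl, which the chosen plan avoids by silylating C11 before C3 is an alcohol. The hardest stereochemistry (quaternary C10 next to C5, and C3) is pushed back into A1, a monocycle in which no ring fusion helps.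
- Comparison: on mechanism the two plans are equal in relying on a six-membered chair-like closure with the bulky C7 substituent equatorial, but the cationic step has competing exits (ene-type proton loss to an isopropenyl group, dehydration at C3) that the phenolate closure lacks. On structure the alternative leaves the hardest centres to its precursor. On step economy the saving at C11 is expected to be outweighed by the C8 deoxygenation and the longer route to A1.

Alternative 2: The cut is the C8–C9 bond, with the C7–C9 bond re-formed, which contracts ring B to the cyclopentanone of the bromomethyl β-keto ester A4. A4 would come from the (S)-Hajos–Parrish ketone A3, whose six-membered enone maps onto ring A (carbonyl = C3) and whose quaternary carbon is C10. In the forward direction Bu3SnH/AIBN would generate the primary C8 radical, which adds to the C9 carbonyl; the cyclopropyloxy radical opens by C7–C9 cleavage to the ester-stabilised C7 radical, and hydrogen transfer gives the ring-expanded keto ester A5 (Dowd–Beckwith ring expansion).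
- In its favour: A3 supplies C10 in enantiopure form from a catalogue compound without a stoichiometric auxiliary, a point on which this alternative is better than the chosen plan. The ring expansion of halomethyl β-keto esters is a well-documented reaction type. The C3 oxygen is in place, so the end game would be equal to steps 14–20. The C7 ester can be equilibrated to the equatorial position, which is the required one.
- Against it here: the trans fusion must be set on the hydrindane before the expansion, a reduction known to be capricious for this enone, whereas the chosen plan gets it from an octalone, which reduces reliably trans. The C9 carbonyl is superfluous and must be removed without disturbing ester or ketal. The C7 configuration is decided by hydrogen transfer to a planar radical and can only be corrected afterwards. Stoichiometric tin is required.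
- Comparison: on structure the plans are equal for ring A, the alternative is better for C10 and worse in carrying an extra oxygen. On mechanism a radical chain with competing direct reduction stands against an ionic closure with competing ortho attack, roughly an even trade. On step economy the sequence to and from A5 is not expected to be shorter than steps 1–13.

Alternative 3: The cut is the C3–C4 bond of ring A, with the aryl–oxygen bond kept. The precursor is the aryl enol ether A6, a ring B cyclohexane with an exocyclic methylene at C5, the quaternary C10 and a two-carbon chain ending in a 2-aryloxypropene unit. In the forward direction catalytic HNTf2 would protonate the enol ether at its terminal carbon (the future C3 methyl), the aryloxy-stabilised C3 cation would be attacked by the methylene carbon C4, and proton loss from C6 would give the octalin A7.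
- In its favour: the hindered tertiary ether is made without arylating a tertiary alcohol, because the C–O bond is formed on an sp2 carbon before the ring exists. On this point the alternative is better than the chosen plan, whose step 16 is one of its weakest. The isomer with equatorial methyl and axial aryloxy is also the thermodynamically preferred one, which helps if the closure is reversible. The steps after A7 (Suzuki coupling, allylation, desilylation) are equal to steps 18–20.
- Against it here: C3 is created in a cation–alkene cyclisation whose facial selectivity depends only on remote centres. Both the enol ether and the tertiary aryl ether product are acid-labile, so hydrolysis, re-ionisation, elimination and loss of the silyl ether all threaten. Proton loss may give the C4=C5 isomer. The C5=C6 bond must then be hydrogenated from the face opposite the angular methyl without touching C–Br and C–Cl. A6 still needs C10 and C7 set in a 1,4-relationship on a monocycle.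
- Comparison: on structure the alternative addresses the ether directly where the chosen plan addresses the decalin directly. On mechanism it exchanges a basic, irreversible closure for an acidic, potentially reversible one. On step economy it saves the methylation and arylation but adds a hydrogenation and a longer precursor synthesis, so no clear gain is expected.

Key step: step 11

## Route

Step 1
Reactants: 1 5-hydroxy-2-methylbenzoic acid
Product: 2 benzyl 5-(benzyloxy)-2-methylbenzoate
Conditions: BnBr (2.3 equiv), K2CO3, DMF, 60 °C
Reagents that add atoms: benzyl bromide, BrCc1ccccc1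
Why: Double O-alkylation (Williamson type): carboxylate and phenoxide are both benzylated by SN2 displacement, so one reagent protects the phenol and turns the acid into a reducible ester.

Step 2
Reactants: 2 benzyl 5-(benzyloxy)-2-methylbenzoate
Product: 3 [5-(benzyloxy)-2-methylphenyl]methanol
Conditions: LiAlH4, THF, 0 °C to rt
Reagents that add atoms: none
Why: Hydride reduction of the ester to the benzylic alcohol; the aryl benzyl ether is inert to LiAlH4 and the benzyl alcohol released is separated on silica.

Step 3
Reactants: 3 [5-(benzyloxy)-2-methylphenyl]methanol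
Product: 4 4-(benzyloxy)-2-(bromomethyl)-1-methylbenzene
Conditions: CBr4, PPh3, CH2Cl2, 0 °C
Reagents that add atoms: carbon tetrabromide, BrC(Br)(Br)Br
Why: Appel bromination of a primary benzylic alcohol under neutral conditions that spare the benzyl ether.

Step 4
Reactants: 5 4-(benzyloxy)butanoic acid; 6 (S)-4-benzyl-2-oxazolidinone
Product: 8 (S)-4-benzyl-3-[4-(benzyloxy)butanoyl]oxazolidin-2-one, via mixed pivalic anhydride 7 (not isolated)
Conditions: PivCl, Et3N, THF, −20 °C; then 6, LiCl, rt
Reagents that add atoms: none
Why: N-Acylation of the oxazolidinone through the mixed anhydride; LiCl/Et3N makes the carbamate nitrogen nucleophilic enough and attack occurs at the unhindered acyl carbon, not at the pivaloyl carbon.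

Step 5
Reactants: 8 (S)-4-benzyl-3-[4-(benzyloxy)butanoyl]oxazolidin-2-one; 4 4-(benzyloxy)-2-(bromomethyl)-1-methylbenzene
Product: 10 (S)-4-benzyl-3-[(2S)-4-(benzyloxy)-2-{[5-(benzyloxy)-2-methylphenyl]methyl}butanoyl]oxazolidin-2-one, via sodium Z-enolate 9 (not isolated)
Conditions: NaN(SiMe3)2, THF, −78 °C; then 4, −78 to −30 °C
Reagents that add atoms: none
Why: Evans asymmetric alkylation: the chelated sodium Z-enolate is attacked by the benzylic bromide on the face opposite the benzyl group of the auxiliary, which sets C7. The descriptor is S in the open-chain compounds and R in the decalin only because the CIP ranking of the two arms changes; the spatial arrangement is the same.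

Step 6
Reactants: 10 (S)-4-benzyl-3-[(2S)-4-(benzyloxy)-2-{[5-(benzyloxy)-2-methylphenyl]methyl}butanoyl]oxazolidin-2-one
Product: 11 methyl (2S)-4-(benzyloxy)-2-{[5-(benzyloxy)-2-methylphenyl]methyl}butanoate
Conditions: MeMgBr, MeOH, CH2Cl2, 0 °C
Reagents that add atoms: methanol, CO
Why: Transesterification of the exocyclic imide carbonyl by the bromomagnesium methoxide formed in the flask; this weakly basic alkoxide removes the auxiliary without epimerising the α-centre, and 6 is recovered.

Step 7
Reactants: 11 methyl (2S)-4-(benzyloxy)-2-{[5-(benzyloxy)-2-methylphenyl]methyl}butanoate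
Product: 13 (3S)-5-(benzyloxy)-3-{[5-(benzyloxy)-2-methylphenyl]methyl}-2-methylpentan-2-ol, via methyl ketone 12 (not isolated)
Conditions: MeMgBr (4 equiv), THF, 0 °C to rt
Reagents that add atoms: methylmagnesium bromide, C[Mg]Br
Why: Double Grignard addition to the ester through the methyl ketone builds the C11 carbinol; the ketone should be consumed faster than it is enolised, so the adjacent stereocentre is expected to survive.

Step 8
Reactants: 13 (3S)-5-(benzyloxy)-3-{[5-(benzyloxy)-2-methylphenyl]methyl}-2-methylpentan-2-ol
Product: 14 {[(3S)-5-(benzyloxy)-3-{[5-(benzyloxy)-2-methylphenyl]methyl}-2-methylpentan-2-yl]oxy}(tert-butyl)dimethylsilane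
Conditions: TBSOTf, 2,6-lutidine, CH2Cl2, 0 °C to rt
Reagents that add atoms: tert-butyldimethylsilyl triflate, CC(C)(C)[Si](C)(C)OS(=O)(=O)C(F)(F)F
Why: Silylation of a hindered tertiary alcohol needs the silyl triflate; the ether later stops the C11 oxygen from displacing the C9 bromide and adds bulk that favours an equatorial C7 group in the key step.

Step 9
Reactants: 14 {[(3S)-5-(benzyloxy)-3-{[5-(benzyloxy)-2-methylphenyl]methyl}-2-methylpentan-2-yl]oxy}(tert-butyl)dimethylsilane
Product: 15 3-[(2S)-2-{2-[(tert-butyldimethylsilyl)oxy]propan-2-yl}-4-hydroxybutyl]-4-methylphenol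
Conditions: H2 (1 atm), Pd/C, EtOAc, rt
Reagents that add atoms: none
Why: Hydrogenolysis cleaves the aryl and the alkyl benzyl ether in one operation and frees the phenol and the primary alcohol; the silyl ether and the arene are not affected.

Step 10
Reactants: 15 3-[(2S)-2-{2-[(tert-butyldimethylsilyl)oxy]propan-2-yl}-4-hydroxybutyl]-4-methylphenol
Product: 16 3-[(2S)-4-bromo-2-{2-[(tert-butyldimethylsilyl)oxy]propan-2-yl}butyl]-4-methylphenol
Conditions: CBr4, PPh3, CH2Cl2, 0 °C
Reagents that add atoms: carbon tetrabromide, BrC(Br)(Br)Br
Why: Appel bromination is selective for the primary alcohol, because a phenol oxygen cannot be displaced at an sp2 carbon; the neutral conditions spare the tertiary silyl ether.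

Step 11
Reactants: 16 3-[(2S)-4-bromo-2-{2-[(tert-butyldimethylsilyl)oxy]propan-2-yl}butyl]-4-methylphenol
Product: 18 (4aS,7R)-7-{2-[(tert-butyldimethylsilyl)oxy]propan-2-yl}-4a-methyl-5,6,7,8-tetrahydronaphthalen-2(4aH)-one, via potassium phenolate 17 (not isolated)
Conditions: KOt-Bu (1.05 equiv), t-BuOH, 0.01 M, 40 to 80 °C
Reagents that add atoms: none
Why: Deprotonation gives the ambident potassium phenolate, whose para carbon C10 displaces bromide from C9 in an intramolecular SN2 reaction; because C10 carries the methyl group the adduct cannot lose a proton and is released as the cross-conjugated cyclohexa-2,5-dienone. The closest known reaction type is the base-mediated intramolecular para-C-alkylation of phenolates bearing haloalkyl or sulfonyloxyalkyl chains, which gives fused 4,4-disubstituted dienones. Ring B closes in a 6-exo-tet mode through the chain C5–C6–C7–C8–C9, with the new bond forming perpendicular to the arene plane. The new stereocentre C10 is controlled by C7: in the chair-like transition state the bulky silyloxypropyl group is equatorial, C1 of the flat ring A is equatorial on ring B and the methyl is axial, which puts the methyl cis to the C7 group (10S with 7R). The step needs C- over O-alkylation, para (C10) over ortho (C4) attack and substitution over elimination. O-Alkylation would require an eight-membered meta-bridged ring and is further disfavoured by hydrogen bonding in t-BuOH and by high dilution; para attack is favoured by the higher charge density at C10, although C4 would also close a six-membered ring; and with one equivalent of base the weakly basic phenolate is the only base, so E2 loss of HBr should be minor. Any product of C4 attack is a phenol and is removed by an alkaline wash, and the silyl ether keeps the C11 oxygen from forming a tetrahydrofuran.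

Step 12
Reactants: 18 (4aS,7R)-7-{2-[(tert-butyldimethylsilyl)oxy]propan-2-yl}-4a-methyl-5,6,7,8-tetrahydronaphthalen-2(4aH)-one
Product: 19 (4aS,7R)-7-{2-[(tert-butyldimethylsilyl)oxy]propan-2-yl}-4a-methyl-4,4a,5,6,7,8-hexahydronaphthalen-2(3H)-one
Conditions: H2 (1 atm), RhCl(PPh3)3 (5 mol %), toluene/EtOH, rt
Reagents that add atoms: none
Why: Homogeneous hydrogenation with RhCl(PPh3)3 discriminates by substitution: the disubstituted C1=C2 bond of a 1,4-dien-3-one is saturated and the trisubstituted C4=C5 bond is left, a selectivity established for steroidal dienones.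

Step 13
Reactants: 19 (4aS,7R)-7-{2-[(tert-butyldimethylsilyl)oxy]propan-2-yl}-4a-methyl-4,4a,5,6,7,8-hexahydronaphthalen-2(3H)-one
Product: 21 (4aS,7R,8aS)-7-{2-[(tert-butyldimethylsilyl)oxy]propan-2-yl}-4a-methyloctahydronaphthalen-2(1H)-one, via lithium enolate 20 (not isolated)
Conditions: Li, NH3(l), THF, t-BuOH (1 equiv), −78 °C; then NH4Cl
Reagents that add atoms: none
Why: Dissolving-metal reduction of the enone: the C5 carbanion is protonated axially, anti to the angular methyl, which gives the trans-fused decalin (5S), and the lithium enolate is protonated to the ketone on quench; silyl ethers are stable to Li/NH3.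

Step 14
Reactants: 21 (4aS,7R,8aS)-7-{2-[(tert-butyldimethylsilyl)oxy]propan-2-yl}-4a-methyloctahydronaphthalen-2(1H)-one
Product: 22 (2R,4aS,7R,8aS)-7-{2-[(tert-butyldimethylsilyl)oxy]propan-2-yl}-2,4a-dimethyldecahydronaphthalen-2-ol
Conditions: MeTi(Oi-Pr)3 (from ClTi(Oi-Pr)3 + MeLi), Et2O, 0 °C to rt
Reagents that add atoms: methyltitanium triisopropoxide, C[Ti](OC(C)C)(OC(C)C)OC(C)C
Why: Carbonyl addition of a bulky, non-basic methyltitanium reagent: it approaches the conformationally locked cyclohexanone along the equatorial trajectory, away from the axial hydrogens at C1 and C5, and should give the equatorial methyl and axial hydroxyl at C3 (3R) without enolisation.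

Step 15
Reactants: 23 2-bromo-4-chloro-1-iodobenzene
Product: 25 (2-bromo-4-chlorophenyl)(2,4,6-trimethoxyphenyl)iodonium tosylate, via hydroxy(tosyloxy)iodoarene 24 (not isolated)
Conditions: mCPBA, TsOH·H2O, MeCN, 77 °C; then 1,3,5-trimethoxybenzene, rt
Reagents that add atoms: 1,3,5-trimethoxybenzene, COc1cc(OC)cc(OC)c1; p-toluenesulfonic acid monohydrate, Cc1ccc(S(=O)(=O)O)cc1.O
Why: One-pot oxidation of the aryl iodide to trivalent iodine followed by electrophilic substitution on the electron-rich trimethoxybenzene gives the unsymmetrical diaryliodonium salt; the trimethoxyphenyl ring is the ligand that is not transferred later.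

Step 16
Reactants: 22 (2R,4aS,7R,8aS)-7-{2-[(tert-butyldimethylsilyl)oxy]propan-2-yl}-2,4a-dimethyldecahydronaphthalen-2-ol; 25 (2-bromo-4-chlorophenyl)(2,4,6-trimethoxyphenyl)iodonium tosylate
Product: 27 2-bromo-4-chlorophenyl (2R,4aS,7R,8aS)-7-{2-[(tert-butyldimethylsilyl)oxy]propan-2-yl}-2,4a-dimethyldecahydronaphthalen-2-yl ether, via sodium alkoxide 26 (not isolated)
Conditions: NaH, toluene, rt; then 25, rt to 40 °C
Reagents that add atoms: none
Why: Metal-free O-arylation of a tertiary alkoxide with a diaryliodonium salt: ligand exchange at trivalent iodine and ligand coupling transfer the more electron-poor, ortho-substituted 2-bromo-4-chlorophenyl group to oxygen, and the trimethoxyphenyl group leaves as the iodoarene. The C3 configuration is untouched because only the O–H bond is broken.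

Step 17
Reactants: 28 2-allyl-4-bromophenol
Product: 29 2-allyl-4-(4,4,5,5-tetramethyl-1,3,2-dioxaborolan-2-yl)phenol
Conditions: B2pin2, Pd(dppf)Cl2 (3 mol %), KOAc, dioxane, 85 °C
Reagents that add atoms: bis(pinacolato)diboron, CC1(C)OB(OC1(C)C)B1OC(C)(C)C(C)(C)O1
Why: Miyaura borylation of the aryl bromide; the weak base KOAc tolerates the free phenol and should not move the allyl double bond.

Step 18
Reactants: 27 2-bromo-4-chlorophenyl (2R,4aS,7R,8aS)-7-{2-[(tert-butyldimethylsilyl)oxy]propan-2-yl}-2,4a-dimethyldecahydronaphthalen-2-yl ether; 29 2-allyl-4-(4,4,5,5-tetramethyl-1,3,2-dioxaborolan-2-yl)phenol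
Product: 30 3-allyl-5'-chloro-2'-{[(2R,4aS,7R,8aS)-7-{2-[(tert-butyldimethylsilyl)oxy]propan-2-yl}-2,4a-dimethyldecahydronaphthalen-2-yl]oxy}biphenyl-4-ol
Conditions: Pd(dppf)Cl2 (5 mol %), K2CO3, dioxane/H2O, 85 °C
Reagents that add atoms: none
Why: Suzuki–Miyaura coupling at the C–Br bond; with Pd(dppf)Cl2 the electron-rich C–Cl bond should not undergo oxidative addition, so the chloride is kept for the next step.

Step 19
Reactants: 30 3-allyl-5'-chloro-2'-{[(2R,4aS,7R,8aS)-7-{2-[(tert-butyldimethylsilyl)oxy]propan-2-yl}-2,4a-dimethyldecahydronaphthalen-2-yl]oxy}biphenyl-4-ol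
Product: 31 3,5'-diallyl-2'-{[(2R,4aS,7R,8aS)-7-{2-[(tert-butyldimethylsilyl)oxy]propan-2-yl}-2,4a-dimethyldecahydronaphthalen-2-yl]oxy}biphenyl-4-ol
Conditions: allylSnBu3, Pd2(dba)3 (2.5 mol %), P(t-Bu)3 (10 mol %), CsF, dioxane, 100 °C
Reagents that add atoms: allyltributylstannane, C=CC[Sn](CCCC)(CCCC)CCCC
Why: Stille coupling of an unactivated aryl chloride, made possible by the bulky electron-rich P(t-Bu)3 ligand on zerovalent palladium and fluoride activation of the stannane; the phenol (as its caesium salt) and the silyl ether are spectators.

Step 20
Reactants: 31 3,5'-diallyl-2'-{[(2R,4aS,7R,8aS)-7-{2-[(tert-butyldimethylsilyl)oxy]propan-2-yl}-2,4a-dimethyldecahydronaphthalen-2-yl]oxy}biphenyl-4-ol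
Product: 32 3,5'-diallyl-2'-{[(2R,4aS,7R,8aS)-7-(2-hydroxypropan-2-yl)-2,4a-dimethyldecahydronaphthalen-2-yl]oxy}biphenyl-4-ol (CNP0342687.1)
Conditions: Bu4NF, THF, 60 °C; then aq. NH4Cl
Reagents that add atoms: none
Why: Fluoride cleavage of the tertiary silyl ether, driven by Si–F bond formation; the non-acidic conditions keep the tertiary alkyl aryl ether intact and should be too mild to move the allyl double bonds.

## Compound list

1 | 5-hydroxy-2-methylbenzoic acid | Cc1ccc(O)cc1C(=O)O | starting material
2 | benzyl 5-(benzyloxy)-2-methylbenzoate | Cc1ccc(OCc2ccccc2)cc1C(=O)OCc1ccccc1 | intermediate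
3 | [5-(benzyloxy)-2-methylphenyl]methanol | Cc1ccc(OCc2ccccc2)cc1CO | intermediate
4 | 4-(benzyloxy)-2-(bromomethyl)-1-methylbenzene | Cc1ccc(OCc2ccccc2)cc1CBr | intermediate
5 | 4-(benzyloxy)butanoic acid | OC(=O)CCCOCc1ccccc1 | starting material
6 | (S)-4-benzyl-2-oxazolidinone | O=C1N[C@@H](Cc2ccccc2)CO1 | starting material
7 | 4-(benzyloxy)butanoic pivalic anhydride (not isolated) | CC(C)(C)C(=O)OC(=O)CCCOCc1ccccc1 | intermediate
8 | (S)-4-benzyl-3-[4-(benzyloxy)butanoyl]oxazolidin-2-one | O=C1OC[C@H](Cc2ccccc2)N1C(=O)CCCOCc1ccccc1 | intermediate
9 | sodium (Z)-enolate of 8 (not isolated) | [Na+].[O-]/C(=C\CCOCc1ccccc1)N1C(=O)OC[C@@H]1Cc1ccccc1 | intermediate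
10 | (S)-4-benzyl-3-[(2S)-4-(benzyloxy)-2-{[5-(benzyloxy)-2-methylphenyl]methyl}butanoyl]oxazolidin-2-one | O=C1OC[C@H](Cc2ccccc2)N1C(=O)[C@@H](Cc1cc(OCc2ccccc2)ccc1C)CCOCc1ccccc1 | intermediate
11 | methyl (2S)-4-(benzyloxy)-2-{[5-(benzyloxy)-2-methylphenyl]methyl}butanoate | COC(=O)[C@@H](Cc1cc(OCc2ccccc2)ccc1C)CCOCc1ccccc1 | intermediate
12 | (3S)-5-(benzyloxy)-3-{[5-(benzyloxy)-2-methylphenyl]methyl}pentan-2-one (not isolated) | CC(=O)[C@@H](Cc1cc(OCc2ccccc2)ccc1C)CCOCc1ccccc1 | intermediate
13 | (3S)-5-(benzyloxy)-3-{[5-(benzyloxy)-2-methylphenyl]methyl}-2-methylpentan-2-ol | CC(C)(O)[C@@H](Cc1cc(OCc2ccccc2)ccc1C)CCOCc1ccccc1 | intermediate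
14 | tert-butyldimethylsilyl ether of 13 | CC(C)(O[Si](C)(C)C(C)(C)C)[C@@H](Cc1cc(OCc2ccccc2)ccc1C)CCOCc1ccccc1 | intermediate
15 | 3-[(2S)-2-{2-[(tert-butyldimethylsilyl)oxy]propan-2-yl}-4-hydroxybutyl]-4-methylphenol | CC(C)(O[Si](C)(C)C(C)(C)C)[C@@H](Cc1cc(O)ccc1C)CCO | intermediate
16 | 3-[(2S)-4-bromo-2-{2-[(tert-butyldimethylsilyl)oxy]propan-2-yl}butyl]-4-methylphenol | Cc1ccc(O)cc1C[C@@H](CCBr)C(C)(C)O[Si](C)(C)C(C)(C)C | intermediate
17 | potassium phenolate of 16 (not isolated) | [K+].[O-]c1ccc(C)c(C[C@@H](CCBr)C(C)(C)O[Si](C)(C)C(C)(C)C)c1 | intermediate
18 | (4aS,7R)-7-{2-[(tert-butyldimethylsilyl)oxy]propan-2-yl}-4a-methyl-5,6,7,8-tetrahydronaphthalen-2(4aH)-one (10-methyl-1,4-dien-3-one, methyl cis to the C7 group) | O=C1C=C[C@]2(C)CC[C@@H](C(C)(C)O[Si](C)(C)C(C)(C)C)CC2=C1 | intermediate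
19 | (4aS,7R)-7-{2-[(tert-butyldimethylsilyl)oxy]propan-2-yl}-4a-methyl-4,4a,5,6,7,8-hexahydronaphthalen-2(3H)-one | O=C1CC[C@]2(C)CC[C@@H](C(C)(C)O[Si](C)(C)C(C)(C)C)CC2=C1 | intermediate
20 | lithium C3–C4 enolate of 21 (not isolated) | [Li+].[O-]C=1CC[C@]2(C)CC[C@@H](C(C)(C)O[Si](C)(C)C(C)(C)C)C[C@H]2C=1 | intermediate
21 | (4aS,7R,8aS)-7-{2-[(tert-butyldimethylsilyl)oxy]propan-2-yl}-4a-methyloctahydronaphthalen-2(1H)-one (trans-fused) | O=C1CC[C@]2(C)CC[C@@H](C(C)(C)O[Si](C)(C)C(C)(C)C)C[C@H]2C1 | intermediate
22 | (2R,4aS,7R,8aS)-7-{2-[(tert-butyldimethylsilyl)oxy]propan-2-yl}-2,4a-dimethyldecahydronaphthalen-2-ol (axial OH, equatorial CH3) | O[C@]1(C)CC[C@]2(C)CC[C@@H](C(C)(C)O[Si](C)(C)C(C)(C)C)C[C@H]2C1 | intermediate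
23 | 2-bromo-4-chloro-1-iodobenzene | Clc1ccc(I)c(Br)c1 | starting material
24 | 2-bromo-4-chloro-1-[hydroxy(tosyloxy)iodo]benzene (not isolated) | OI(OS(=O)(=O)c1ccc(C)cc1)c1ccc(Cl)cc1Br | intermediate
25 | (2-bromo-4-chlorophenyl)(2,4,6-trimethoxyphenyl)iodonium tosylate | COc1cc(OC)c([I+]c2ccc(Cl)cc2Br)c(OC)c1.Cc1ccc(S(=O)(=O)[O-])cc1 | intermediate
26 | sodium alkoxide of 22 (not isolated) | [Na+].[O-][C@]1(C)CC[C@]2(C)CC[C@@H](C(C)(C)O[Si](C)(C)C(C)(C)C)C[C@H]2C1 | intermediate
27 | 2-bromo-4-chlorophenyl (2R,4aS,7R,8aS)-7-{2-[(tert-butyldimethylsilyl)oxy]propan-2-yl}-2,4a-dimethyldecahydronaphthalen-2-yl ether | Clc1ccc(O[C@]2(C)CC[C@]3(C)CC[C@@H](C(C)(C)O[Si](C)(C)C(C)(C)C)C[C@H]3C2)c(Br)c1 | intermediate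
28 | 2-allyl-4-bromophenol | C=CCc1cc(Br)ccc1O | starting material
29 | 2-allyl-4-(4,4,5,5-tetramethyl-1,3,2-dioxaborolan-2-yl)phenol | C=CCc1cc(B2OC(C)(C)C(C)(C)O2)ccc1O | intermediate
30 | 3-allyl-5'-chloro-2'-{[(2R,4aS,7R,8aS)-7-{2-[(tert-butyldimethylsilyl)oxy]propan-2-yl}-2,4a-dimethyldecahydronaphthalen-2-yl]oxy}biphenyl-4-ol | Clc1ccc(O[C@]2(C)CC[C@]3(C)CC[C@@H](C(C)(C)O[Si](C)(C)C(C)(C)C)C[C@H]3C2)c(-c2ccc(O)c(CC=C)c2)c1 | intermediate
31 | 3,5'-diallyl-2'-{[(2R,4aS,7R,8aS)-7-{2-[(tert-butyldimethylsilyl)oxy]propan-2-yl}-2,4a-dimethyldecahydronaphthalen-2-yl]oxy}biphenyl-4-ol | C=CCc1ccc(O[C@]2(C)CC[C@]3(C)CC[C@@H](C(C)(C)O[Si](C)(C)C(C)(C)C)C[C@H]3C2)c(-c2ccc(O)c(CC=C)c2)c1 | intermediate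
32 | 3,5'-diallyl-2'-{[(2R,4aS,7R,8aS)-7-(2-hydroxypropan-2-yl)-2,4a-dimethyldecahydronaphthalen-2-yl]oxy}biphenyl-4-ol | C=CCc1ccc(O[C@]2(C)CC[C@]3(C)CC[C@@H](C(C)(C)O)C[C@H]3C2)c(-c2ccc(O)c(CC=C)c2)c1 | target

## Step count and least certain steps

Total: 20 steps. Longest linear sequence: 17 steps from 1 (steps 1–3, 5–14, 16, 18–20); steps 4, 15 and 17 are side branches.

Step 11 (key step). The most likely failure is closure through the unsubstituted ortho carbon C4, which also forms a six-membered ring and is made irreversible by rearomatisation. Intermolecular O-alkylation at higher concentration and facial leakage, if the equatorial preference of the C7 group is not decisive, are lesser concerns. Fallback, setting out from 16 and returning at 18: NBS (2 equiv, MeCN, 0 °C) should brominate both free ortho positions, the para position being occupied by the methyl, to give 2,6-dibromo-3-[(2S)-4-bromo-2-{2-[(tert-butyldimethylsilyl)oxy]propan-2-yl}butyl]-4-methylphenol F1. KOt-Bu in t-BuOH then leaves the para carbon as the only carbon nucleophile that can give a stable product and should give the 1,3-dibromo analogue of the dienone, (4aS,7R)-1,3-dibromo-7-{2-[(tert-butyldimethylsilyl)oxy]propan-2-yl}-4a-methyl-5,6,7,8-tetrahydronaphthalen-2(4aH)-one F2. Palladium-catalysed formate reduction of the two vinylic C–Br bonds (Pd(OAc)2, PPh3, HCO2H, Et3N, DMF, 60 °C) leads back to 18.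

Step 16. The aryl transfer to the hindered axial tertiary alkoxide may be slow, so that base-induced decomposition of the iodonium salt (aryne formation, transfer of the wrong ligand) or elimination of the alkoxide takes over. Fallback, setting out from 22 and returning at 27: the potassium alkoxide (KN(SiMe3)2, THF) should displace fluoride from 4-chloro-1-fluoro-2-nitrobenzene by nucleophilic aromatic substitution to give the 4-chloro-2-nitrophenyl ether F3. Reduction with Fe/NH4Cl in EtOH/H2O gives the 2-amino-4-chlorophenyl ether F4, and a non-aqueous Sandmeyer bromination (t-BuONO, CuBr2, MeCN) gives 27.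

Step 14. Facial selectivity may be incomplete (axial attack giving the C3 epimer), and the mild titanium reagent may add sluggishly to a ketone. Fallback, setting out from 21 and returning at 22: Corey–Chaykovsky epoxidation with dimethylsulfoxonium methylide (Me3S(O)I, NaH, DMSO/THF) adds reversibly and closes from the betaine with the new C–C bond equatorial, giving the spiro-epoxide with axial oxygen F5. Hydride opening at the CH2 terminus (LiEt3BH, THF, 0 °C) gives 22.

Step 19. Oxidative addition into the electron-rich C–Cl bond may be slow, which leaves room for palladium hydride mediated migration of the allyl double bonds into conjugation and for reductive loss of chlorine. Fallback, setting out from 30 and returning at 31: Miyaura borylation of the chloride (B2pin2, Pd2(dba)3, XPhos, KOAc, dioxane, 100 °C) gives the arylboronate F6. Coupling with excess allyl bromide (Pd(PPh3)4, K2CO3, DMF, 70 °C) reverses the polarity of the allylation and at the same time O-allylates the phenol, giving the allyl ether F7. Palladium-catalysed removal of the O-allyl group (Pd(PPh3)4, morpholine, THF) gives 31; the C-allyl groups are inert to it.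

Step 20. Cleavage of the hindered tertiary silyl ether may be incomplete under conditions mild enough to avoid base-induced double-bond migration and acid-induced ionisation of the tertiary aryl ether. Fallback, setting out from 27 and returning at 32: the silyl group is removed before any allyl group or free phenol is present, where forcing fluoride conditions (Bu4NF, DMF, 90 °C) are tolerated, giving the bromo chloro aryl ether with free C11 carbinol F8. Suzuki coupling with 29 as in step 18 gives the biaryl carbinol F9, and Stille allylation as in step 19 gives 32 directly.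

## Further compounds

F1 | step 11 | 2,6-dibromo-3-[(2S)-4-bromo-2-{2-[(tert-butyldimethylsilyl)oxy]propan-2-yl}butyl]-4-methylphenol | Cc1cc(Br)c(O)c(Br)c1C[C@@H](CCBr)C(C)(C)O[Si](C)(C)C(C)(C)C
F2 | step 11 | (4aS,7R)-1,3-dibromo-7-{2-[(tert-butyldimethylsilyl)oxy]propan-2-yl}-4a-methyl-5,6,7,8-tetrahydronaphthalen-2(4aH)-one | O=C1C(Br)=C[C@]2(C)CC[C@@H](C(C)(C)O[Si](C)(C)C(C)(C)C)CC2=C1Br
F3 | step 16 | 4-chloro-2-nitrophenyl (2R,4aS,7R,8aS)-7-{2-[(tert-butyldimethylsilyl)oxy]propan-2-yl}-2,4a-dimethyldecahydronaphthalen-2-yl ether | Clc1ccc(O[C@]2(C)CC[C@]3(C)CC[C@@H](C(C)(C)O[Si](C)(C)C(C)(C)C)C[C@H]3C2)c([N+](=O)[O-])c1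
F4 | step 16 | 2-amino-4-chlorophenyl (2R,4aS,7R,8aS)-7-{2-[(tert-butyldimethylsilyl)oxy]propan-2-yl}-2,4a-dimethyldecahydronaphthalen-2-yl ether | Clc1ccc(O[C@]2(C)CC[C@]3(C)CC[C@@H](C(C)(C)O[Si](C)(C)C(C)(C)C)C[C@H]3C2)c(N)c1
F5 | step 14 | C3 spiro-epoxide of 21 (oxygen axial, CH2 equatorial) | O1C[C@]12CC[C@]3(C)CC[C@@H](C(C)(C)O[Si](C)(C)C(C)(C)C)C[C@H]3C2
F6 | step 19 | 3-allyl-2'-{[(2R,4aS,7R,8aS)-7-{2-[(tert-butyldimethylsilyl)oxy]propan-2-yl}-2,4a-dimethyldecahydronaphthalen-2-yl]oxy}-5'-(4,4,5,5-tetramethyl-1,3,2-dioxaborolan-2-yl)biphenyl-4-ol | CC1(C)OB(OC1(C)C)c1ccc(O[C@]2(C)CC[C@]3(C)CC[C@@H](C(C)(C)O[Si](C)(C)C(C)(C)C)C[C@H]3C2)c(-c2ccc(O)c(CC=C)c2)c1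
F7 | step 19 | allyl ether of 31 (3,5'-diallyl-4-(allyloxy)biphenyl-2'-yl decalinyl ether) | C=CCOc1ccc(cc1CC=C)-c1cc(CC=C)ccc1O[C@]1(C)CC[C@]2(C)CC[C@@H](C(C)(C)O[Si](C)(C)C(C)(C)C)C[C@H]2C1
F8 | step 20 | 2-bromo-4-chlorophenyl (2R,4aS,7R,8aS)-7-(2-hydroxypropan-2-yl)-2,4a-dimethyldecahydronaphthalen-2-yl ether | Clc1ccc(O[C@]2(C)CC[C@]3(C)CC[C@@H](C(C)(C)O)C[C@H]3C2)c(Br)c1
F9 | step 20 | 3-allyl-5'-chloro-2'-{[(2R,4aS,7R,8aS)-7-(2-hydroxypropan-2-yl)-2,4a-dimethyldecahydronaphthalen-2-yl]oxy}biphenyl-4-ol | Clc1ccc(O[C@]2(C)CC[C@]3(C)CC[C@@H](C(C)(C)O)C[C@H]3C2)c(-c2ccc(O)c(CC=C)c2)c1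
A1 | alternative 1 | ring A hydroxy aldehyde with a formylmethyl arm on C10 and a prenyl group on C5 | O[C@]1(C)CC[C@](C)(CC=O)[C@@H](CC=C(C)C)C1
A2 | alternative 1 | decalin 3,8,11-triol | O[C@]2(C)CC[C@]3(C)C[C@@H](O)[C@@H](C(C)(C)O)C[C@H]3C2
A3 | alternative 2 | (S)-Hajos–Parrish ketone, (7aS)-7a-methyl-2,3,7,7a-tetrahydro-1H-indene-1,5(6H)-dione | O=C1CC[C@]2(C)C(=O)CCC2=C1
A4 | alternative 2 | trans-hydrindanone bromomethyl β-keto ester, C3 ketal (C7 either epimer) | C12(OCCO1)CC[C@]3(C)C(=O)C(CBr)(C(=O)OC)C[C@H]3C2
A5 | alternative 2 | trans-decalin 9-ketone 7-methyl ester, C3 ketal | C12(OCCO1)CC[C@]3(C)C(=O)C[C@@H](C(=O)OC)C[C@H]3C2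
A6 | alternative 3 | 2-bromo-4-chlorophenyl enol ether with exocyclic C5 methylene | C=C(Oc1ccc(Cl)cc1Br)CC[C@]1(C)CC[C@@H](C(C)(C)O[Si](C)(C)C(C)(C)C)CC1=C
A7 | alternative 3 | C5=C6 octalin tertiary aryl ether | Clc1ccc(O[C@]2(C)CC[C@]3(C)CC[C@@H](C(C)(C)O[Si](C)(C)C(C)(C)C)C=C3C2)c(Br)c1
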